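One equivalent of Qb was the unit I counted in: Qe has used one Qb per Qa, and whatever has gone on from Qe has used two.

| flask | Qa | Qb | remark | time |
|---|---|---|---|---|
| zeta | 0.40 M | 2.5 equiv | run made earlier |  |
| theta | 0.40 M | 4 equiv | run made earlier |  |
| eta | 0.60 M | 1.8 equiv | run made earlier |  |
| flask | 0.40 M | 1.80 equiv |  | 8.0 min |

| run | time / min | Qa / % | Qe / % |
|---|---|---|---|
| zeta | 0.667 | 0 | 0 |
| zeta | 2.00 | 0 | 0 |
| zeta | 3.00 | 0.2 | 0 |
| zeta | 5.00 | 0.2 | 0.4 |
| zeta | 8.00 | 0 | 0.3 |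
| zeta | 10.0 | 0 | 0.1 |
| theta | 0.667 | 0 | 0.5 |
| theta | 2.00 | 0.1 | 1.1 |
| theta | 3.00 | 0 | 0.7 |
| theta | 5.00 | 0 | 0.7 |
| theta | 8.00 | 0 | 0 |
| theta | 10.0 | 1.1 | 0 |
| eta | 0.833 | 4.1 | 4.6 |
| eta | 1.33 | 3.3 | 4.2 |
| eta | 2.50 | 2.5 | 3.4 |
| eta | 5.00 | 2.6 | 4.6 |
| eta | 10.0 | 1.4 | 4.9 |

(scatter of a reading: 0.5 percentage points)

- amount of Qa at 8.0 min, in percent of the Qa charged
- amount of Qe at 8.0 min, in percent of the Qa charged
- amount of Qf at 8.0 min, in percent of the Qa charged



Zeta and theta, with 2.5 equiv and 4 equiv, showed Qe of 0.1 % and 0 % at 10.0 min, while eta, with 1.8 equiv, still showed 4.9 % at 10.0 min. I therefore assumed that Qb was the limiting reagent in eta and had been wholly taken up.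

I then reckoned in two ways the share of Qa that had gone on past Qe in eta. Subtracting the last Qa and Qe readings from the charge gave 93.7 %. Counting Qb gave 87.5 %: this is the Qb count, half of the Qb charged less the Qe standing. The two parted by 6.2 percentage points, against a scatter of 0.5 points.

Eta's readings showed which one cheated. Qa went from 4.1 % to 1.4 % while Qe went from 4.6 % to 4.9 %, which I read as Qa leaving by a way that did not pass through Qe. The subtraction books such Qa as having gone on past Qe, so I trusted the count.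

The count holds no concentration, so I carried it from eta at 0.60 M to the flask at 0.40 M, with the same 1.80 equiv. For the flask I committed to Qe near eta's reading and to 87.5 % as the share past Qe. No reading told me how much of that share was Qf.

The forecast gave 2.5 % Qa, 6 % Qe and 91.5 % Qf on the ground that “the flask should resemble eta”, and its Qf stood above my count.

The flask gave 2.39 % Qa, 4.08 % Qe and 56.0 % Qf at 8.0 min, with 31.9 % of Qg, which no reading had shown, beside the Qf.

    Qa + Qb → Qe + Qc (k = 0.840 L mol⁻¹ s⁻¹)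
    Qb + Qe → Qg (k = 0.570 L mol⁻¹ s⁻¹)
    Qb + Qe → Qf + Qc (k = 1.00 L mol⁻¹ s⁻¹)
    2 Qa → Qd (k = 0.0400 L mol⁻¹ s⁻¹)

With Qb at 0 % and the flask's own Qe, the Qb count gave 88.0 %, and Qf and Qg together came to 87.9 %. A neighbour of this flask with 0.720 equiv of Qb ended with Qb at 0 % and Qe at 24.2 %, so its count gave 23.9 %, and its Qf and Qg together came to 23.9 %.

The runs are simulated for substances that don't exist; noise was put on by code.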